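Each 2,3-diaryl-2,3-dihydrobenzofuran ring (O1, C2, C3, C3a, C7a) is carried as a six-membered 2,4-diarylchroman-3-one and contracted by photochemical loss of CO. C2 (benzylic, O-bound) and C3 (doubly benzylic) are ideal radical termini, so their recombination forges the C2–C3 bond; both rings contract in one operation on a centrosymmetric precursor. That precursor grows from a trans-fused pair of eight-membered carbocycles sharing the central CH–CH bond. It is obtained from a 14-membered cyclic diyne (Sonogashira cyclodimerisation; the alkyne geometry excludes seven-membered closure) by hydration, transannular oxidative enolate coupling, aryl addition and ionic hydrogenation.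

Key step: step 14

Remark: the target SMILES describes a meso compound (the two halves are mirror images, inversion centre on the central CH–CH bond), so only relative stereocontrol is planned; centres that are destroyed later (C2 and C3 of the chroman rings in 22–24) are left undefined in the SMILES.

Ring labels: ring A = 4-oxyphenyl on the eight-membered ring; ring B = 3,5-dioxygenated ring inside the eight-membered ring; ring C = benzo ring of the benzofuran; ring D = 4-oxyphenyl on C2 of the heterocycle. "Ring-fusion carbons" are the two CH of the central bond.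

Step 1
Reactants: 1 3,5-dimethoxybenzoic acid
Product: 2 2-iodo-3,5-dimethoxybenzoic acid
Conditions: NIS, CF3CO2H (cat.), MeCN, rt
Reagents that add atoms: N-iodosuccinimide, O=C1CCC(=O)N1I
Why: Electrophilic aromatic iodination at C2 (ortho and para to the methoxy groups), the position between the two methoxy groups being the more hindered.

Step 2
Reactants: 2 2-iodo-3,5-dimethoxybenzoic acid; 3 1-bromo-3,5-dimethoxybenzene
Product: 6 (2-bromo-6-hydroxy-4-methoxyphenyl)(2-iodo-3,5-dimethoxyphenyl)methanone, via acid chloride 4 (not isolated), via tetramethoxy ketone 5 (not isolated)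
Conditions: (COCl)2, DMF (cat.), CH2Cl2, rt; then 3, SnCl4, 0 °C to rt; then BCl3, −78 to 0 °C
Reagents that add atoms: none
Why: Friedel–Crafts acylation of the activated bromoarene para to one methoxy group and ortho to bromine (as in its Vilsmeier formylation), followed in the same flask by chelation-controlled BCl3 cleavage of the single methoxy group ortho to the carbonyl.

Step 3
Reactants: 6 (2-bromo-6-hydroxy-4-methoxyphenyl)(2-iodo-3,5-dimethoxyphenyl)methanone
Product: 7 3-bromo-2-[(2-iodo-3,5-dimethoxyphenyl)methyl]-5-methoxyphenol
Conditions: Et3SiH, BF3·OEt2, CH2Cl2/MeCN, 0 °C to rt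
Reagents that add atoms: none
Why: Ionic hydrogenation of the electron-rich diaryl ketone to the diarylmethane, which removes the carbonyl that would otherwise condense (indenone formation) with the ortho-acyl group created in step 6; the aryl halides are untouched.

Step 4
Reactants: 7 3-bromo-2-[(2-iodo-3,5-dimethoxyphenyl)methyl]-5-methoxyphenol; 8 ethynyl(trimethyl)silane
Product: 9 3-bromo-2-({3,5-dimethoxy-2-[(trimethylsilyl)ethynyl]phenyl}methyl)-5-methoxyphenol
Conditions: PdCl2(PPh3)2 (5 mol %), CuI (10 mol %), Et3N, THF, 45 °C
Reagents that add atoms: none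
Why: Sonogashira coupling at the C–I bond only, because oxidative addition of zerovalent palladium to the aryl iodide is far faster than to the aryl bromide.

Step 5
Reactants: 9 3-bromo-2-({3,5-dimethoxy-2-[(trimethylsilyl)ethynyl]phenyl}methyl)-5-methoxyphenol (two molecules)
Product: 12 cyclic diyne dimer, via terminal alkyne 10 (not isolated), via open-chain dimer 11 (not isolated)
Conditions: Pd(PPh3)4 (10 mol %), CuI (10 mol %), CsF, Et3N, DMF, 80 °C, syringe-pump addition (final 2 mM)
Reagents that add atoms: none
Why: Fluoride-triggered desilylative Sonogashira coupling joins ring B of one molecule to ring C of the other; a diarylalkyne cannot sit in the seven-membered ring that closure within one molecule would need, so the first ring that can form is the 14-membered head-to-tail cyclodimer, which fixes the crossed connectivity of the target.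

Step 6
Reactants: 12 cyclic diyne dimer
Product: 13 cyclic bis(deoxybenzoin)
Conditions: (IPr)AuCl (5 mol %), AgSbF6 (5 mol %), 1,4-dioxane/H2O (10:1), 80 °C
Reagents that add atoms: water (two molecules), O
Why: Gold-catalysed Markovnikov-type hydration of both alkynes, water adding to the alkyne carbon on ring B whose ortho and para methoxy groups stabilise the positive charge (ring C carries only meta oxygen), so both carbonyl groups end up next to ring B.

Step 7
Reactants: 13 cyclic bis(deoxybenzoin)
Product: 15 trans-fused bicyclic 1,4-diketone, via tetrasilyl bis(enol ether) 14 (not isolated)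
Conditions: Me3SiOTf, Et3N, CH2Cl2, 0 °C; evaporation; Cu(OTf)2, Cu2O, MeCN, 0 °C to rt; then K2CO3, MeOH, rt
Reagents that add atoms: none
Why: Transannular oxidative coupling of the bis(silyl enol ether) by divalent copper (the phenols are masked as silyl ethers in the same operation) forms the central C–C bond and both eight-membered rings; both new stereocentres are alpha to a ketone, so the basic methanol treatment should equilibrate them to the trans-fused centrosymmetric isomer, in which each large group on the new bond has only one large gauche neighbour.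

Step 8
Reactants: 15 trans-fused bicyclic 1,4-diketone; 16 (4-methoxyphenyl)magnesium bromide (two molecules)
Product: 17 bis(tertiary alcohol)
Conditions: 16 (6 equiv), CeCl3, THF, −78 to 0 °C
Reagents that add atoms: none
Why: Organocerium 1,2-addition of one aryl group to each of the two hindered, enolisable aryl ketones (two further equivalents are consumed by the phenols); ring A is expected to enter anti to the ring C on the adjacent carbon, but these carbinol centres become cations in step 9.

Step 9
Reactants: 17 bis(tertiary alcohol)
Product: 18 bicyclic bisphenol core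
Conditions: Et3SiH, CF3CO2H, CH2Cl2, −40 to 0 °C
Reagents that add atoms: none
Why: Ionic hydrogenation: each doubly aryl-stabilised tertiary cation (any cyclic ether formed from the 1,4-diol re-ionises) should accept hydride from the face anti to the ring C on the neighbouring ring-fusion carbon, which places the new hydrogen cis to that carbon's hydrogen as the target requires.

Step 10
Reactants: 19 (4-methoxyphenyl)acetaldehyde
Product: 20 (E)-2-(4-methoxyphenyl)ethenyl acetate
Conditions: Ac2O, Et3N, DMAP (cat.), CH2Cl2, rt
Reagents that add atoms: acetic anhydride, CC(=O)OC(C)=O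
Why: Enol ester formation by O-acylation of the conjugated enolate of an arylacetaldehyde; the E/Z composition does not matter because both centres derived from this alkene are erased later.

Step 11
Reactants: 18 bicyclic bisphenol core; 20 (E)-2-(4-methoxyphenyl)ethenyl acetate (two molecules)
Product: 22 bis(chroman-3-yl acetate), via bis(quinone methide) 21 (not isolated)
Conditions: Ag2O (4 equiv), 20 (6 equiv), benzene, 50 °C, dark
Reagents that add atoms: none
Why: Ag2O oxidises each of the two ortho-benzylphenols to an ortho-quinone methide, and each quinone methide takes up one molecule of the electron-rich styrene 20 in an inverse-electron-demand hetero-Diels–Alder reaction with the regiochemistry of anethole (oxygen to the carbon bearing ring D); the new C4 centre should be set by the eight-membered ring, which keeps ring B on the face of ring C opposite to the Ar2CH group of the adjacent ring-fusion carbon, while C2 and C3 form as mixtures.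

Step 12
Reactants: 22 bis(chroman-3-yl acetate)
Product: 23 bis(chroman-3-ol)
Conditions: K2CO3, MeOH/THF, rt
Reagents that add atoms: none
Why: Base-catalysed transesterification (methanolysis) of the two secondary acetates.

Step 13
Reactants: 23 bis(chroman-3-ol)
Product: 24 bis(2,4-diarylchroman-3-one)
Conditions: Dess–Martin periodinane, NaHCO3, CH2Cl2, 0 °C to rt, argon
Reagents that add atoms: none
Why: Dess–Martin oxidation of the secondary alcohols; C4 of each ketone is epimerisable and should keep ring B on the face dictated by the eight-membered ring.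

Step 14
Reactants: 24 bis(2,4-diarylchroman-3-one)
Product: 25 decamethyl ether of the target
Conditions: hν (313 nm), degassed benzene (2 mM), rt
Reagents that add atoms: none
Why: Irradiation into the n→π* band of each saturated ketone causes alpha-cleavage (both flanking carbons give stabilised radicals: C2 is benzylic and oxygen-substituted, C4 doubly benzylic) and the acyl radical then loses CO, leaving a 1,5-biradical. Each dihydrofuran ring is closed by radical–radical recombination of C2 with C4 (ring contraction from six to five atoms by extrusion of the carbonyl carbon), the closest known reaction type being the photodecarbonylation of dibenzyl ketones and of 2,6-diarylcyclohexanones to 1,2-diarylcyclopentanes. Neither radical carbon has a beta-hydrogen, so disproportionation cannot compete and recombination is the only productive exit. The stereocentre at C3 of each dihydrofuran should be controlled by the eight-membered ring, which holds ring B on the face of ring C opposite to the Ar2CH group of the adjacent ring-fusion carbon in ketone, biradical and product alike. The stereocentre at C2 is controlled by C3: the freely rotating alpha-aryloxybenzyl radical should close through the transition state with the two aryl groups trans, and any cis isomer is corrected in step 15. The step needs selective excitation of the carbonyl among ten methoxyarene rings and CO loss faster than beta-scission of the aryloxy bond, secured by irradiating above 300 nm and by the high stability of both benzylic radicals.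

Step 15
Reactants: 25 decamethyl ether of the target
Product: 26 CNP0224452.1
Conditions: BBr3, CH2Cl2, −78 °C to rt; then MeOH/H2O
Reagents that add atoms: none
Why: Lewis-acid cleavage of the ten aryl methyl ethers (the dihydrobenzofuran C–O bonds are expected to survive, as in permethylated resveratrol oligomers), with any cis-dihydrobenzofuran epimerising to trans by reversible ionisation at C2.

Compound list

1 | 3,5-dimethoxybenzoic acid | COc1cc(OC)cc(c1)C(=O)O | starting material
2 | 2-iodo-3,5-dimethoxybenzoic acid | COc1cc(OC)c(I)c(c1)C(=O)O | intermediate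
3 | 1-bromo-3,5-dimethoxybenzene | COc1cc(Br)cc(OC)c1 | starting material
4 | 2-iodo-3,5-dimethoxybenzoyl chloride | COc1cc(OC)c(I)c(c1)C(=O)Cl | intermediate (not isolated)
5 | (2-bromo-4,6-dimethoxyphenyl)(2-iodo-3,5-dimethoxyphenyl)methanone | COc1cc(OC)c(I)c(c1)C(=O)c1c(Br)cc(OC)cc1OC | intermediate (not isolated)
6 | (2-bromo-6-hydroxy-4-methoxyphenyl)(2-iodo-3,5-dimethoxyphenyl)methanone | COc1cc(OC)c(I)c(c1)C(=O)c1c(Br)cc(OC)cc1O | intermediate
7 | 3-bromo-2-[(2-iodo-3,5-dimethoxyphenyl)methyl]-5-methoxyphenol | COc1cc(OC)c(I)c(c1)Cc1c(Br)cc(OC)cc1O | intermediate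
8 | ethynyl(trimethyl)silane | C#C[Si](C)(C)C | starting material
9 | 3-bromo-2-({3,5-dimethoxy-2-[(trimethylsilyl)ethynyl]phenyl}methyl)-5-methoxyphenol | COc1cc(OC)c(C#C[Si](C)(C)C)c(c1)Cc1c(Br)cc(OC)cc1O | intermediate
10 | 3-bromo-2-[(2-ethynyl-3,5-dimethoxyphenyl)methyl]-5-methoxyphenol | COc1cc(OC)c(C#C)c(c1)Cc1c(Br)cc(OC)cc1O | intermediate (not isolated)
11 | open-chain dimer: alkyne of one unit of 10 joined to the brominated carbon of a second unit; one C–Br and one terminal alkyne remain | COc1cc(OC)c(C#Cc2cc(OC)cc(O)c2Cc2cc(OC)cc(OC)c2C#C)c(c1)Cc1c(Br)cc(OC)cc1O | intermediate (not isolated)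
12 | cyclic diyne dimer: 14-membered ring made of two diarylacetylene units (ring B of one half to ring C of the other) and two ArCH2Ar bridges; achiral | C1#Cc2cc(OC)cc(O)c2Cc2cc(OC)cc(OC)c2C#Cc2cc(OC)cc(O)c2Cc2cc(OC)cc(OC)c12 | intermediate
13 | cyclic bis(deoxybenzoin): each alkyne of 12 turned into C(=O)–CH2, carbonyl on ring B, CH2 on ring C | O=C1Cc2cc(OC)cc(O)c2Cc2cc(OC)cc(OC)c2C(=O)Cc2cc(OC)cc(O)c2Cc2cc(OC)cc(OC)c12 | intermediate
14 | tetrakis(trimethylsilyl) derivative of 13: two silyl enol ethers and two aryl silyl ethers | C[Si](C)(C)OC1=Cc2cc(OC)cc(O[Si](C)(C)C)c2Cc2cc(OC)cc(OC)c2C(O[Si](C)(C)C)=Cc2cc(OC)cc(O[Si](C)(C)C)c2Cc2cc(OC)cc(OC)c12 | intermediate (not isolated)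
15 | trans-fused bicyclic 1,4-diketone: two eight-membered rings share the new CH–CH bond, its two hydrogens anti; meso | O=C1c2c(OC)cc(OC)cc2Cc2c(O)cc(OC)cc2[C@H]2C(=O)c3c(OC)cc(OC)cc3Cc3c(O)cc(OC)cc3[C@H]12 | intermediate
16 | (4-methoxyphenyl)magnesium bromide | COc1ccc([Mg]Br)cc1 | starting material
17 | bis(tertiary alcohol): ring A added to both ketones of 15, drawn with ring A anti to the ring C on the adjacent carbon; meso | COc1ccc([C@@]2(O)c3c(OC)cc(OC)cc3Cc3c(O)cc(OC)cc3[C@H]3[C@](O)(c4ccc(OC)cc4)c4c(OC)cc(OC)cc4Cc4c(O)cc(OC)cc4[C@H]23)cc1 | intermediate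
18 | bicyclic bisphenol core: each Ar2CH hydrogen cis to the hydrogen of the neighbouring ring-fusion carbon, ring fusion trans; meso | COc1ccc([C@@H]2c3c(OC)cc(OC)cc3Cc3c(O)cc(OC)cc3[C@H]3[C@@H](c4ccc(OC)cc4)c4c(OC)cc(OC)cc4Cc4c(O)cc(OC)cc4[C@H]23)cc1 | intermediate
19 | (4-methoxyphenyl)acetaldehyde | COc1ccc(CC=O)cc1 | starting material
20 | (E)-2-(4-methoxyphenyl)ethenyl acetate | COc1ccc(/C=C/OC(C)=O)cc1 | intermediate
21 | bis(ortho-quinone methide) of 18: each phenol ring C as a 6-(arylmethylidene)cyclohexa-2,4-dienone | COc1ccc([C@@H]2c3c(OC)cc(OC)cc3C=C3C(=O)C=C(OC)C=C3[C@H]3[C@@H](c4ccc(OC)cc4)c4c(OC)cc(OC)cc4C=C4C(=O)C=C(OC)C=C4[C@H]23)cc1 | intermediate (not isolated)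
22 | bis(chroman-3-yl acetate): on each ring C a chroman with ring D at C2, acetoxy at C3, ring B at C4 (C4 as in the target, C2/C3 mixture) | COc1ccc([C@@H]2c3c(OC)cc(OC)cc3[C@H]3c4c(cc(OC)cc4[C@H]4[C@@H](c5ccc(OC)cc5)c5c(OC)cc(OC)cc5[C@@H]5c6c(cc(OC)cc6[C@H]24)OC(c2ccc(OC)cc2)C5OC(C)=O)OC(c2ccc(OC)cc2)C3OC(C)=O)cc1 | intermediate
23 | bis(chroman-3-ol): 22 with both acetates cleaved | COc1ccc([C@@H]2c3c(OC)cc(OC)cc3[C@H]3c4c(cc(OC)cc4[C@H]4[C@@H](c5ccc(OC)cc5)c5c(OC)cc(OC)cc5[C@@H]5c6c(cc(OC)cc6[C@H]24)OC(c2ccc(OC)cc2)C5O)OC(c2ccc(OC)cc2)C3O)cc1 | intermediate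
24 | bis(2,4-diarylchroman-3-one): ring D at C2 (undefined), ring B at C4 on the face of ring C opposite to the Ar2CH group | COc1ccc([C@@H]2c3c(OC)cc(OC)cc3[C@H]3c4c(cc(OC)cc4[C@H]4[C@@H](c5ccc(OC)cc5)c5c(OC)cc(OC)cc5[C@@H]5c6c(cc(OC)cc6[C@H]24)OC(c2ccc(OC)cc2)C5=O)OC(c2ccc(OC)cc2)C3=O)cc1 | intermediate
25 | decamethyl ether of the target: both dihydrobenzofurans 2,3-trans, all centres as in the target; meso | COc1ccc([C@@H]2c3c(OC)cc(OC)cc3[C@H]3c4c(cc(OC)cc4[C@H]4[C@@H](c5ccc(OC)cc5)c5c(OC)cc(OC)cc5[C@@H]5c6c(cc(OC)cc6[C@H]24)O[C@H]5c2ccc(OC)cc2)O[C@@H]3c2ccc(OC)cc2)cc1 | intermediate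
26 | CNP0224452.1 | Oc1ccc([C@@H]2c3c(O)cc(O)cc3[C@H]3c4c(cc(O)cc4[C@H]4[C@@H](c5ccc(O)cc5)c5c(O)cc(O)cc5[C@@H]5c6c(cc(O)cc6[C@H]24)O[C@H]5c2ccc(O)cc2)O[C@@H]3c2ccc(O)cc2)cc1 | target

Total step count: 15. Longest linear sequence: 14 steps (steps 1–9 and 11–15, from 3,5-dimethoxybenzoic acid).

Steps most likely to fail

1. Step 7. The two enol ethers may couple between molecules, or the electron-rich rings may be oxidised, instead of the transannular C–C bond forming. The fallback sets out from 13 and comes back at 15, and it replaces the oxidative coupling by carbene dimerisation. Diazo transfer to both activated methylene groups (4-acetamidobenzenesulfonyl azide, DBU, MeCN) gives the bis(alpha-diazo ketone) F3. Slow addition of F3 to Rh2(OAc)4 in CH2Cl2 should join the two carbenoid carbons across the ring to give the bicyclic ene-dione F4. Zn in AcOH reduces the ene-dione to the 1,4-diketone, and K2CO3 in MeOH equilibrates it to trans-fused 15.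

2. Step 5. Chain growth may outrun ring closure, so that linear oligomers form instead of the cyclodimer. The fallback sets out from 9 and comes back at 12, and it builds the ring stepwise. One portion of 9 is converted into the aryl iodide F1 (aromatic Finkelstein reaction: CuI, NaI, trans-N,N'-dimethylcyclohexane-1,2-diamine, dioxane, 110 °C). A second portion is desilylated to 10 (K2CO3, MeOH), now isolated. Sonogashira coupling of 10 with F1 at room temperature (PdCl2(PPh3)2, CuI, Et3N) engages only the iodide and gives the silyl-capped open-chain dimer F2, which has one C–Br and one protected alkyne. CsF, Pd(PPh3)4 and CuI under high dilution then close the ring within one molecule to 12.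

3. Step 14. The excited ketone may break the aryloxy C–O bond (fragmentation to quinone methide and arylketene) faster than it loses CO, and recombination at the doubly benzylic carbon may not be face-selective. The fallback sets out from 18 and comes back at 25, and it moves the extruded carbonyl to the other side of C2. Oxidation of 18 with Ag2O gives 21, which is trapped with (4-methoxyphenyl)ketene (from (4-methoxyphenyl)acetyl chloride and i-Pr2NEt) in a hetero-Diels–Alder reaction to give the bis(3,4-diaryl-3,4-dihydrocoumarin) F5. Irradiation of F5 at 254 nm (MeCN, quartz) cleaves the aryl ester O–acyl bond, the arylacetyl radical loses CO, and O–C recombination contracts each lactone to the dihydrobenzofuran. Photo-Fries return to carbon is geometrically blocked, and the diaryl-substituted carbon is never a radical, so its configuration from the cycloaddition is kept.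

Further compounds

F1 | step 5 | 3-iodo-2-({3,5-dimethoxy-2-[(trimethylsilyl)ethynyl]phenyl}methyl)-5-methoxyphenol | COc1cc(OC)c(C#C[Si](C)(C)C)c(c1)Cc1c(I)cc(OC)cc1O
F2 | step 5 | silyl-capped open-chain dimer (one C–Br, one trimethylsilyl alkyne) | COc1cc(OC)c(C#Cc2cc(OC)cc(O)c2Cc2cc(OC)cc(OC)c2C#C[Si](C)(C)C)c(c1)Cc1c(Br)cc(OC)cc1O
F3 | step 7 | bis(alpha-diazo ketone) of 13 | O=C1C(=[N+]=[N-])c2cc(OC)cc(O)c2Cc2cc(OC)cc(OC)c2C(=O)C(=[N+]=[N-])c2cc(OC)cc(O)c2Cc2cc(OC)cc(OC)c12
F4 | step 7 | bicyclic ene-dione (central C=C shared by both eight-membered rings) | O=C1c2c(OC)cc(OC)cc2Cc2c(O)cc(OC)cc2C2=C1c1cc(OC)cc(O)c1Cc1cc(OC)cc(OC)c1C2=O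
F5 | step 14 | bis(3,4-diaryl-3,4-dihydrocoumarin): ring D at C3 (undefined), ring B at C4 as in the target | COc1ccc([C@@H]2c3c(OC)cc(OC)cc3[C@H]3c4c(cc(OC)cc4[C@H]4[C@@H](c5ccc(OC)cc5)c5c(OC)cc(OC)cc5[C@@H]5c6c(cc(OC)cc6[C@H]24)OC(=O)C5c2ccc(OC)cc2)OC(=O)C3c2ccc(OC)cc2)cc1
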